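The 1,2-dioxolane (ring A: two oxygens, C3, C4, C5) is disconnected at C3–C4 and O–C5. This exploits a hidden match: C4 and C5 with its methyl are the carbons of a 2-methylalk-1-ene whose chain C5–C10 with the C7 methyl is the skeleton of (R)-citronellal, while C3, its methyl and the C1–C2 arm form a methyl ketone at the peroxyketal level. One SnCl4-promoted peroxycarbenium–alkene [3+2] annulation thus closes the ring, makes two skeletal bonds and creates both quaternary centres. Its precursors are a triethylsilyl peroxyketal with a TBDPS-protected C1 alcohol and an alkene pivalate free of other π-nucleophiles; the styryl diene follows by Julia–Kocienski olefination.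

Key step: step 9

Remark (numbering): chain atoms run from C1 (carboxyl carbon) to C15 (phenyl-bearing carbon). The C3 descriptor reads R while the C1 arm is CH2CH2O and S once C1 is CHO or CO2H; the geometry (trans-3,5-dimethyl) is unchanged.

Assumption: the four C3/C5 diastereomers formed in step 9 are separable by chromatography at the stage of 15.

**Alkene fragment**

Step 1
Reactants: 1 (R)-citronellal
Product: 2 (4R)-4,8-dimethylnon-7-en-2-ol
Conditions: MeMgBr (1.2 equiv), Et2O, 0 °C; then aq NH4Cl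
Reagents that add atoms: methylmagnesium bromide, C[Mg]Br
Why: Grignard 1,2-addition to the aldehyde installs the future C5 methyl; the new carbinol centre forms unselectively but is destroyed by oxidation in step 4, and the C7 centre, β to the carbonyl, is untouched.

Step 2
Reactants: 2 (4R)-4,8-dimethylnon-7-en-2-ol
Product: 4 (4R)-4-methylheptane-1,6-diol, via secondary ozonide 3 (not isolated)
Conditions: O3, CH2Cl2, −78 °C; then NaBH4, MeOH, −78 °C → rt
Reagents that add atoms: ozone, [O-][O+]=O
Why: Ozonolysis cleaves the trisubstituted alkene and borohydride reduction of the ozonide (reductive work-up) should deliver the C10 primary alcohol, the isopropylidene carbon leaving as propan-2-ol.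

Step 3
Reactants: 4 (4R)-4-methylheptane-1,6-diol
Product: 5 (4R)-6-hydroxy-4-methylheptyl pivalate
Conditions: PivCl (1.05 equiv), pyridine, CH2Cl2, −20 → 0 °C
Reagents that add atoms: pivaloyl chloride, CC(C)(C)C(=O)Cl
Why: Sterically controlled selective acylation, the bulky acid chloride esterifying the primary hydroxyl much faster than the secondary one.

Step 4
Reactants: 5 (4R)-6-hydroxy-4-methylheptyl pivalate
Product: 6 (4R)-4-methyl-6-oxoheptyl pivalate
Conditions: Dess–Martin periodinane, CH2Cl2, rt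
Reagents that add atoms: none
Why: Dess–Martin oxidation converts the secondary alcohol into the methyl ketone under neutral conditions that leave the ester alone, and the C7 centre (β to the new carbonyl) cannot enolise.

Step 5
Reactants: 6 (4R)-4-methyl-6-oxoheptyl pivalate
Product: 7 (4R)-4,6-dimethylhept-6-en-1-yl pivalate
Conditions: Ph3PCH3Br, KOtBu, THF, 0 °C → rt
Reagents that add atoms: methyltriphenylphosphonium bromide, [Br-].C[P+](c1ccccc1)(c1ccccc1)c1ccccc1
Why: Wittig methylenation of the methyl ketone with the non-stabilised ylide creates the C4=C5 1,1-disubstituted alkene, the hindered pivalate being far less electrophilic than the ketone.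

**Peroxyketal fragment**

Step 6
Reactants: 8 3-methylbut-3-en-1-ol
Product: 9 tert-butyl[(3-methylbut-3-en-1-yl)oxy]diphenylsilane
Conditions: TBDPSCl, imidazole, CH2Cl2, rt
Reagents that add atoms: tert-butyl(chloro)diphenylsilane, CC(C)(C)[Si](Cl)(c1ccccc1)c1ccccc1
Why: Imidazole-mediated silylation gives a bulky, Lewis-acid-stable ether whose oxygen is a poor nucleophile.

Step 7
Reactants: 9 tert-butyl[(3-methylbut-3-en-1-yl)oxy]diphenylsilane
Product: 11 tert-butyl(3-hydroperoxy-3-methoxybutoxy)diphenylsilane, via ketone O-oxide 10 (not isolated)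
Conditions: O3, MeOH/CH2Cl2 (1:4), −78 °C; N2 purge; concentrate cold (no reductive work-up)
Reagents that add atoms: ozone, [O-][O+]=O; methanol, CO
Why: Criegee ozonolysis in methanol, in which the primary ozonide of a 1,1-disubstituted alkene fragments to formaldehyde and the more substituted ketone O-oxide 10, which methanol traps as the α-methoxy hydroperoxide.

Step 8
Reactants: 11 tert-butyl(3-hydroperoxy-3-methoxybutoxy)diphenylsilane
Product: 12 tert-butyl{3-methoxy-3-[(triethylsilyl)peroxy]butoxy}diphenylsilane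
Conditions: Et3SiCl, imidazole, DMF, 0 °C
Reagents that add atoms: chlorotriethylsilane, CC[Si](Cl)(CC)CC
Why: O-Silylation of the hydroperoxide, which is more acidic and more nucleophilic than an alcohol, proceeds under basic conditions that do not ionise the ketal.

**Key step**

Step 9
Reactants: 12 tert-butyl{3-methoxy-3-[(triethylsilyl)peroxy]butoxy}diphenylsilane; 7 (4R)-4,6-dimethylhept-6-en-1-yl pivalate
Product: 15 (4R)-5-[(3R,5R)-5-{2-[(tert-butyldiphenylsilyl)oxy]ethyl}-3,5-dimethyl-1,2-dioxolan-3-yl]-4-methylpentyl pivalate, via peroxycarbenium ion 13 (not isolated), via tertiary carbocation 14 (not isolated)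
Conditions: 7 (1.0 equiv), 12 (1.5 equiv), SnCl4 (1.5 equiv), CH2Cl2, −78 °C; aq NaHCO3; separation of diastereomers by chromatography
Reagents that add atoms: none
Why: SnCl4 abstracts methoxide from 12 to give the acyclic peroxycarbenium ion 13; the CH2 terminus of alkene 7 (C4) adds to C3 in the Markovnikov sense to give the tertiary C5 cation 14, and the silylated peroxy oxygen captures C5 with transfer of the triethylsilyl group to methoxide, which closes ring A and returns the Lewis acid. This is the known SnCl4-mediated [3+2] annulation of triethylsilyl peroxyketals with 1,1-disubstituted alkenes giving 3,3,5,5-tetrasubstituted 1,2-dioxolanes. The single ring formed, the 1,2-dioxolane, closes stepwise by five-membered oxygen-to-carbocation recombination at C5, which has no trajectory constraint because the electrophile is a free tertiary cation. C3 becomes stereogenic when the planar carbenium carbon is attacked and C5 when the planar cation is captured; neither event is biased by the remote C7 centre and methyl versus CH2R differ little in the envelope-like closure, so all four C3/C5 isomers are expected and the (3R,5R,7R) trans-dimethyl isomer is isolated by chromatography, C7 being carried unchanged from 1. The step needs chemo- and regioselectivity: 7 contains no second π-nucleophile because the chain alkenes are installed later, tertiary cation formation fixes the orientation of addition, the pivalate carbonyl could reach C5 only through a nine-membered ring, and the TBDPS ether oxygen, which could reach C5 through a six-membered ring, is too hindered and too weakly nucleophilic to compete with five-membered peroxide closure.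

**Sulfone fragment**

Step 10
Reactants: 16 1-phenylprop-2-en-1-ol
Product: 18 ethyl (4E)-5-phenylpent-4-enoate, via ketene acetal 17 (not isolated)
Conditions: MeC(OEt)3 (excess), EtCO2H (cat.), 140 °C, EtOH distilled off
Reagents that add atoms: triethyl orthoacetate, CCOC(C)(OCC)OCC
Why: Johnson–Claisen rearrangement, in which orthoester exchange and loss of ethanol give ketene acetal 17, whose chair [3,3] shift with the phenyl group pseudo-equatorial should give the conjugated E alkene.

Step 11
Reactants: 18 ethyl (4E)-5-phenylpent-4-enoate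
Product: 19 (4E)-5-phenylpent-4-en-1-ol
Conditions: LiAlH4, THF, 0 °C; then H2O
Reagents that add atoms: none
Why: LiAlH4 reduction of the ester to the primary alcohol, the isolated styrenyl alkene being inert to hydride.

Step 12
Reactants: 19 (4E)-5-phenylpent-4-en-1-ol
Product: 20 1-phenyl-5-{[(4E)-5-phenylpent-4-en-1-yl]sulfanyl}-1H-tetrazole
Conditions: 1-phenyl-1H-tetrazole-5-thiol, PPh3, DIAD, THF, 0 °C → rt
Reagents that add atoms: 1-phenyl-1H-tetrazole-5-thiol, Sc1nnnn1-c1ccccc1
Why: Mitsunobu thioetherification, the acidic tetrazolethiol displacing the activated primary alkoxyphosphonium ion.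

Step 13
Reactants: 20 1-phenyl-5-{[(4E)-5-phenylpent-4-en-1-yl]sulfanyl}-1H-tetrazole
Product: 21 1-phenyl-5-{[(4E)-5-phenylpent-4-en-1-yl]sulfonyl}-1H-tetrazole
Conditions: (NH4)6Mo7O24·4H2O (cat.), 30% aq H2O2, EtOH, 0 °C → rt
Reagents that add atoms: hydrogen peroxide, OO
Why: Molybdate-catalysed peroxide oxidation takes the sulfide to the sulfone, sulfur being oxidised much faster than the unfunctionalised alkene.

**End game**

Step 14
Reactants: 15 (4R)-5-[(3R,5R)-5-{2-[(tert-butyldiphenylsilyl)oxy]ethyl}-3,5-dimethyl-1,2-dioxolan-3-yl]-4-methylpentyl pivalate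
Product: 22 (4R)-5-[(3R,5R)-5-{2-[(tert-butyldiphenylsilyl)oxy]ethyl}-3,5-dimethyl-1,2-dioxolan-3-yl]-4-methylpentan-1-ol
Conditions: NaOMe (0.3 equiv), MeOH, rt
Reagents that add atoms: none
Why: Methoxide-catalysed transesterification removes the pivalate; the ring has no hydrogen on C3 or C5, so base-induced (Kornblum–DeLaMare) peroxide cleavage is not possible, and the TBDPS ether is stable to these conditions.

Step 15
Reactants: 22 (4R)-5-[(3R,5R)-5-{2-[(tert-butyldiphenylsilyl)oxy]ethyl}-3,5-dimethyl-1,2-dioxolan-3-yl]-4-methylpentan-1-ol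
Product: 23 (4R)-5-[(3R,5R)-5-{2-[(tert-butyldiphenylsilyl)oxy]ethyl}-3,5-dimethyl-1,2-dioxolan-3-yl]-4-methylpentanal
Conditions: Dess–Martin periodinane, CH2Cl2, 0 °C → rt
Reagents that add atoms: none
Why: Dess–Martin oxidation gives the C10 aldehyde under neutral, non-reducing conditions that spare the O–O bond and the silyl ether.

Step 16
Reactants: 23 (4R)-5-[(3R,5R)-5-{2-[(tert-butyldiphenylsilyl)oxy]ethyl}-3,5-dimethyl-1,2-dioxolan-3-yl]-4-methylpentanal; 21 1-phenyl-5-{[(4E)-5-phenylpent-4-en-1-yl]sulfonyl}-1H-tetrazole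
Product: 25 tert-butyl{2-[(3R,5R)-3,5-dimethyl-5-[(2R,5E,9E)-2-methyl-10-phenyldeca-5,9-dien-1-yl]-1,2-dioxolan-3-yl]ethoxy}diphenylsilane, via β-alkoxy sulfone 24 (not isolated)
Conditions: 21 (1.3 equiv), KN(SiMe3)2, DME, −55 °C; then 23, −55 °C → rt; aq NH4Cl
Reagents that add atoms: none
Why: Julia–Kocienski olefination, in which the potassium sulfonyl carbanion should add to the aldehyde preferentially in the anti sense (open transition state in DME) and Smiles rearrangement with anti-periplanar loss of SO2 and tetrazolyl oxide gives the E C10=C11 alkene, the stabilised carbanion being too weak a nucleophile to attack the hindered di-tertiary peroxide at low temperature.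

Step 17
Reactants: 25 tert-butyl{2-[(3R,5R)-3,5-dimethyl-5-[(2R,5E,9E)-2-methyl-10-phenyldeca-5,9-dien-1-yl]-1,2-dioxolan-3-yl]ethoxy}diphenylsilane
Product: 26 2-[(3R,5R)-3,5-dimethyl-5-[(2R,5E,9E)-2-methyl-10-phenyldeca-5,9-dien-1-yl]-1,2-dioxolan-3-yl]ethan-1-ol
Conditions: Bu4NF, THF, 0 °C → rt; aq NH4Cl
Reagents that add atoms: none
Why: Fluoride-induced desilylation driven by the Si–F bond frees the C1 alcohol without affecting the peroxide or the alkenes.

Step 18
Reactants: 26 2-[(3R,5R)-3,5-dimethyl-5-[(2R,5E,9E)-2-methyl-10-phenyldeca-5,9-dien-1-yl]-1,2-dioxolan-3-yl]ethan-1-ol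
Product: 28 2-[(3S,5R)-3,5-dimethyl-5-[(2R,5E,9E)-2-methyl-10-phenyldeca-5,9-dien-1-yl]-1,2-dioxolan-3-yl]acetic acid, via aldehyde 27 (not isolated)
Conditions: TEMPO (0.2 equiv), PhI(OAc)2 (2.2 equiv), MeCN/H2O (1:1), rt
Reagents that add atoms: water, O
Why: Oxoammonium (TEMPO) oxidation with PhI(OAc)2 as terminal oxidant takes the alcohol to aldehyde 27 and, through its hydrate, to the acid in one pot; the weakly acidic medium should avoid β-elimination of the peroxide and leave the alkenes untouched.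

**Compound list**

1 | (R)-citronellal | C[C@H](CCC=C(C)C)CC=O | starting material
2 | (4R)-4,8-dimethylnon-7-en-2-ol (both C2 epimers) | CC(O)C[C@H](C)CCC=C(C)C | intermediate
3 | (4R)-6-(5,5-dimethyl-1,2,4-trioxolan-3-yl)-4-methylhexan-2-ol (secondary ozonide, not isolated) | CC(O)C[C@H](C)CCC1OOC(C)(C)O1 | intermediate
4 | (4R)-4-methylheptane-1,6-diol (both C6 epimers) | CC(O)C[C@H](C)CCCO | intermediate
5 | (4R)-6-hydroxy-4-methylheptyl pivalate | CC(O)C[C@H](C)CCCOC(=O)C(C)(C)C | intermediate
6 | (4R)-4-methyl-6-oxoheptyl pivalate | CC(=O)C[C@H](C)CCCOC(=O)C(C)(C)C | intermediate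
7 | (4R)-4,6-dimethylhept-6-en-1-yl pivalate | C=C(C)C[C@H](C)CCCOC(=O)C(C)(C)C | intermediate
8 | 3-methylbut-3-en-1-ol | C=C(C)CCO | starting material
9 | tert-butyl[(3-methylbut-3-en-1-yl)oxy]diphenylsilane | C=C(C)CCO[Si](c1ccccc1)(c1ccccc1)C(C)(C)C | intermediate
10 | 4-[(tert-butyldiphenylsilyl)oxy]butan-2-one O-oxide (carbonyl oxide, not isolated) | CC(=[O+][O-])CCO[Si](c1ccccc1)(c1ccccc1)C(C)(C)C | intermediate
11 | tert-butyl(3-hydroperoxy-3-methoxybutoxy)diphenylsilane (racemic) | CC(OC)(OO)CCO[Si](c1ccccc1)(c1ccccc1)C(C)(C)C | intermediate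
12 | tert-butyl{3-methoxy-3-[(triethylsilyl)peroxy]butoxy}diphenylsilane (racemic) | CC(OC)(CCO[Si](c1ccccc1)(c1ccccc1)C(C)(C)C)OO[Si](CC)(CC)CC | intermediate
13 | {4-[(tert-butyldiphenylsilyl)oxy]butan-2-ylidene}[(triethylsilyl)oxy]oxonium (peroxycarbenium ion, not isolated) | CC(CCO[Si](c1ccccc1)(c1ccccc1)C(C)(C)C)=[O+]O[Si](CC)(CC)CC | intermediate
14 | (7R)-1-[(tert-butyldiphenylsilyl)oxy]-3,5,7-trimethyl-10-(pivaloyloxy)-3-[(triethylsilyl)peroxy]decan-5-ylium (tertiary C5 cation, not isolated) | C[C@H](CCCOC(=O)C(C)(C)C)C[C+](C)CC(C)(CCO[Si](c1ccccc1)(c1ccccc1)C(C)(C)C)OO[Si](CC)(CC)CC | intermediate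
15 | (4R)-5-[(3R,5R)-5-{2-[(tert-butyldiphenylsilyl)oxy]ethyl}-3,5-dimethyl-1,2-dioxolan-3-yl]-4-methylpentyl pivalate (chain C3 R, C5 R, C7 R; trans-3,5-dimethyl) | C[C@H](CCCOC(=O)C(C)(C)C)C[C@]1(C)C[C@@](C)(CCO[Si](c2ccccc2)(c2ccccc2)C(C)(C)C)OO1 | intermediate
16 | 1-phenylprop-2-en-1-ol (racemic) | C=CC(O)c1ccccc1 | starting material
17 | [1-(1-ethoxyethenyloxy)prop-2-en-1-yl]benzene (ketene acetal, not isolated) | C=CC(OC(=C)OCC)c1ccccc1 | intermediate
18 | ethyl (4E)-5-phenylpent-4-enoate | CCOC(=O)CC/C=C/c1ccccc1 | intermediate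
19 | (4E)-5-phenylpent-4-en-1-ol | OCCC/C=C/c1ccccc1 | intermediate
20 | 1-phenyl-5-{[(4E)-5-phenylpent-4-en-1-yl]sulfanyl}-1H-tetrazole | c1ccccc1/C=C/CCCSc1nnnn1-c1ccccc1 | intermediate
21 | 1-phenyl-5-{[(4E)-5-phenylpent-4-en-1-yl]sulfonyl}-1H-tetrazole | O=S(=O)(CCC/C=C/c1ccccc1)c1nnnn1-c1ccccc1 | intermediate
22 | (4R)-5-[(3R,5R)-5-{2-[(tert-butyldiphenylsilyl)oxy]ethyl}-3,5-dimethyl-1,2-dioxolan-3-yl]-4-methylpentan-1-ol | C[C@H](CCCO)C[C@]1(C)C[C@@](C)(CCO[Si](c2ccccc2)(c2ccccc2)C(C)(C)C)OO1 | intermediate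
23 | (4R)-5-[(3R,5R)-5-{2-[(tert-butyldiphenylsilyl)oxy]ethyl}-3,5-dimethyl-1,2-dioxolan-3-yl]-4-methylpentanal | C[C@H](CCC=O)C[C@]1(C)C[C@@](C)(CCO[Si](c2ccccc2)(c2ccccc2)C(C)(C)C)OO1 | intermediate
24 | potassium β-alkoxy sulfone from addition of metalated 21 to 23 (C10 alkoxide, C11 sulfone, diastereomer mixture, not isolated) | C[C@H](CCC([O-])C(CC/C=C/c2ccccc2)S(=O)(=O)c2nnnn2-c2ccccc2)C[C@]1(C)C[C@@](C)(CCO[Si](c2ccccc2)(c2ccccc2)C(C)(C)C)OO1.[K+] | intermediate
25 | tert-butyl{2-[(3R,5R)-3,5-dimethyl-5-[(2R,5E,9E)-2-methyl-10-phenyldeca-5,9-dien-1-yl]-1,2-dioxolan-3-yl]ethoxy}diphenylsilane | C[C@H](CC/C=C/CC/C=C/c1ccccc1)C[C@]1(C)C[C@@](C)(CCO[Si](c2ccccc2)(c2ccccc2)C(C)(C)C)OO1 | intermediate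
26 | 2-[(3R,5R)-3,5-dimethyl-5-[(2R,5E,9E)-2-methyl-10-phenyldeca-5,9-dien-1-yl]-1,2-dioxolan-3-yl]ethan-1-ol | C[C@H](CC/C=C/CC/C=C/c1ccccc1)C[C@]1(C)C[C@@](C)(CCO)OO1 | intermediate
27 | 2-[(3S,5R)-3,5-dimethyl-5-[(2R,5E,9E)-2-methyl-10-phenyldeca-5,9-dien-1-yl]-1,2-dioxolan-3-yl]acetaldehyde (not isolated) | C[C@H](CC/C=C/CC/C=C/c1ccccc1)C[C@]1(C)C[C@@](C)(CC=O)OO1 | intermediate
28 | 2-[(3S,5R)-3,5-dimethyl-5-[(2R,5E,9E)-2-methyl-10-phenyldeca-5,9-dien-1-yl]-1,2-dioxolan-3-yl]acetic acid | C[C@H](CC/C=C/CC/C=C/c1ccccc1)C[C@]1(C)C[C@@](C)(CC(=O)O)OO1 | target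

**Totals**

Total step count: 18. Longest linear sequence: 11 steps (steps 1–5, 9, 14–18).

**Steps most likely to fail**

Step 9. Both planar cationic carbons (C3 in 13, C5 in 14) can be attacked from either face, so the four diastereomers may form in comparable amounts and resist separation. Cation 14 may also lose a proton and give open-chain unsaturated peroxides instead of closing ring A. The fallback sets out from 7 and comes back at 15; it builds the ring by peroxide conjugate addition and sets C3 by nucleophilic substitution on a cyclic cation.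
- Cross-metathesis of 7 with but-3-en-2-one (second-generation Hoveyda–Grubbs catalyst, CH2Cl2, 40 °C) should give (4R,6E)-4,6-dimethyl-8-oxonon-6-en-1-yl pivalate F1.
- Conjugate addition of H2O2 under mild amine catalysis, followed by spontaneous peroxyhemiketal closure, should give (4R)-5-(5-hydroxy-3,5-dimethyl-1,2-dioxolan-3-yl)-4-methylpentyl pivalate F2.
- Acid-catalysed exchange (MeOH, cat. TsOH) should give (4R)-5-(5-methoxy-3,5-dimethyl-1,2-dioxolan-3-yl)-4-methylpentyl pivalate F3.
- TiCl4-mediated substitution with allyltrimethylsilane through the cyclic dioxolan-3-yl cation should give (4R)-5-[(3R,5R)-3,5-dimethyl-5-(prop-2-en-1-yl)-1,2-dioxolan-3-yl]-4-methylpentyl pivalate F4. The nucleophile should prefer the face anti to the larger C5 substituent, which is the trans-dimethyl arrangement; the C5 epimers relative to C7 are separated here.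
- Ozonolysis with NaBH4 work-up, which leaves the dialkyl peroxide intact, should give (4R)-5-[(3R,5R)-5-(2-hydroxyethyl)-3,5-dimethyl-1,2-dioxolan-3-yl]-4-methylpentyl pivalate F5.
- Silylation (TBDPSCl, imidazole) returns 15.

Step 16. Addition of the metalated sulfone to the unbranched aldehyde may be poorly diastereoselective, eroding the E geometry at C10=C11. The basic medium may also enolise the precious aldehyde 23 (self-condensation). The fallback sets out from 22 and 19 and comes back at 25; it reverses the polarity of the two partners.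
- Mesylation of 22 (MsCl, Et3N) gives (4R)-5-[(3R,5R)-5-{2-[(tert-butyldiphenylsilyl)oxy]ethyl}-3,5-dimethyl-1,2-dioxolan-3-yl]-4-methylpentyl methanesulfonate F6.
- Displacement with potassium 1-phenyltetrazole-5-thiolate in DMF gives 5-{[(4R)-5-[(3R,5R)-5-{2-[(tert-butyldiphenylsilyl)oxy]ethyl}-3,5-dimethyl-1,2-dioxolan-3-yl]-4-methylpentyl]sulfanyl}-1-phenyl-1H-tetrazole F7. No phosphine is used, since it could deoxygenate the peroxide.
- Oxidation with H2O2 and catalytic (NH4)6Mo7O24·4H2O gives 5-{[(4R)-5-[(3R,5R)-5-{2-[(tert-butyldiphenylsilyl)oxy]ethyl}-3,5-dimethyl-1,2-dioxolan-3-yl]-4-methylpentyl]sulfonyl}-1-phenyl-1H-tetrazole F8.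
- Dess–Martin oxidation of 19 gives (4E)-5-phenylpent-4-enal F9.
- Julia–Kocienski olefination under Barbier conditions (KN(SiMe3)2 added to F8 and excess F9 in DME at −55 °C) should give 25. The simple aldehyde is used in excess and a different adduct pair decides the E/Z ratio.

Step 7. The primary ozonide may fragment partly in the opposite sense (formaldehyde O-oxide plus ketone), and the α-methoxy hydroperoxide may lose methanol or hydrogen peroxide during concentration and chromatography. The fallback sets out from 9 and comes back at 11; it installs the hydroperoxide by acetal exchange instead of carbonyl oxide trapping.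
- Ozonolysis of 9 with Me2S work-up gives 4-[(tert-butyldiphenylsilyl)oxy]butan-2-one F10.
- HC(OMe)3, MeOH and catalytic TsOH give tert-butyl(3,3-dimethoxybutoxy)diphenylsilane F11.
- Acid-catalysed exchange of one methoxy group with ethereal H2O2 (cat. camphorsulfonic acid, 0 °C) should give 11.

**Further compounds**

F1 | step 9 | (4R,6E)-4,6-dimethyl-8-oxonon-6-en-1-yl pivalate | CC(=O)/C=C(\C)C[C@H](C)CCCOC(=O)C(C)(C)C
F2 | step 9 | (4R)-5-(5-hydroxy-3,5-dimethyl-1,2-dioxolan-3-yl)-4-methylpentyl pivalate (ring-centre mixture) | C[C@H](CCCOC(=O)C(C)(C)C)CC1(C)CC(C)(O)OO1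
F3 | step 9 | (4R)-5-(5-methoxy-3,5-dimethyl-1,2-dioxolan-3-yl)-4-methylpentyl pivalate (ring-centre mixture) | C[C@H](CCCOC(=O)C(C)(C)C)CC1(C)CC(C)(OC)OO1
F4 | step 9 | (4R)-5-[(3R,5R)-3,5-dimethyl-5-(prop-2-en-1-yl)-1,2-dioxolan-3-yl]-4-methylpentyl pivalate | C[C@H](CCCOC(=O)C(C)(C)C)C[C@]1(C)C[C@@](C)(CC=C)OO1
F5 | step 9 | (4R)-5-[(3R,5R)-5-(2-hydroxyethyl)-3,5-dimethyl-1,2-dioxolan-3-yl]-4-methylpentyl pivalate | C[C@H](CCCOC(=O)C(C)(C)C)C[C@]1(C)C[C@@](C)(CCO)OO1
F6 | step 16 | (4R)-5-[(3R,5R)-5-{2-[(tert-butyldiphenylsilyl)oxy]ethyl}-3,5-dimethyl-1,2-dioxolan-3-yl]-4-methylpentyl methanesulfonate | C[C@H](CCCOS(C)(=O)=O)C[C@]1(C)C[C@@](C)(CCO[Si](c2ccccc2)(c2ccccc2)C(C)(C)C)OO1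
F7 | step 16 | 5-{[(4R)-5-[(3R,5R)-5-{2-[(tert-butyldiphenylsilyl)oxy]ethyl}-3,5-dimethyl-1,2-dioxolan-3-yl]-4-methylpentyl]sulfanyl}-1-phenyl-1H-tetrazole | C[C@H](CCCSc2nnnn2-c2ccccc2)C[C@]1(C)C[C@@](C)(CCO[Si](c2ccccc2)(c2ccccc2)C(C)(C)C)OO1
F8 | step 16 | 5-{[(4R)-5-[(3R,5R)-5-{2-[(tert-butyldiphenylsilyl)oxy]ethyl}-3,5-dimethyl-1,2-dioxolan-3-yl]-4-methylpentyl]sulfonyl}-1-phenyl-1H-tetrazole | C[C@H](CCCS(=O)(=O)c2nnnn2-c2ccccc2)C[C@]1(C)C[C@@](C)(CCO[Si](c2ccccc2)(c2ccccc2)C(C)(C)C)OO1
F9 | step 16 | (4E)-5-phenylpent-4-enal | O=CCC/C=C/c1ccccc1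
F10 | step 7 | 4-[(tert-butyldiphenylsilyl)oxy]butan-2-one | CC(=O)CCO[Si](c1ccccc1)(c1ccccc1)C(C)(C)C
F11 | step 7 | tert-butyl(3,3-dimethoxybutoxy)diphenylsilane | CC(OC)(OC)CCO[Si](c1ccccc1)(c1ccccc1)C(C)(C)C
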